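**Assumption:** the ketoreductase in step 6 is an (R)-selective (anti-Prelog) enzyme picked by screening a commercial panel; the target is taken as the (2S)-flavanone encoded by the SMILES. The route is designed on paper and has not been run.

## Retrosynthetic overview

1. Target ⇐ global MOM removal from the protected (2S)-flavanone, whose C4 ketone comes from oxidation of a flavan-4-ol (C4 is carried as a silyl-protected alcohol so that SN2 at C2 is not pre-empted by β-elimination to a chalcone).
2. Rings A and B are bought as aromatics. Ring C is the only ring built and is closed last, at O1–C2, by intramolecular Mitsunobu etherification with inversion: (R)-carbinol → (2S).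
3. C4–C4a bond: aryllithium from 2,4-diprenylphloroglucinol tris-MOM ether plus the Weinreb amide of an (R)-β-silyloxy acid; one ortho-MOM is then removed under chelation control to free the ring-closing phenol.
4. C2 stereocentre: ketoreductase reduction of an achiral aryl β-keto ester made from 3,5-dihydroxyacetophenone.
5. Prenyl groups: two successive directed ortho-metalation/prenylation steps on phloroglucinol tris-MOM ether.

## Route

**Step 1**
Reactants: 1, phloroglucinol
Product: 2, 1,3,5-tris(methoxymethoxy)benzene
Conditions: NaH, MOMCl, DMF, 0 °C → rt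
Reagents that add atoms: chloromethyl methyl ether, COCCl
Why: Williamson-type O-alkylation of the triphenoxide; MOM serves later as ortho-metalation director and as carbonyl-chelating group.

**Step 2**
Reactants: 2
Product: 3, 1,3,5-tris(methoxymethoxy)-2-(3-methylbut-2-en-1-yl)benzene
Conditions: n-BuLi, TMEDA, THF, 0 °C, 1 h; then prenyl bromide, −78 °C → rt
Reagents that add atoms: prenyl bromide, CC(C)=CCBr
Why: directed ortho-metalation at a CH flanked by two OMOM groups, then SN2 alkylation of the aryllithium by the allylic bromide.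

**Step 3**
Reactants: 3
Product: 4, 1,3,5-tris(methoxymethoxy)-2,4-bis(3-methylbut-2-en-1-yl)benzene
Conditions: n-BuLi, TMEDA, THF, 0 °C; then prenyl bromide, −78 °C → rt
Reagents that add atoms: prenyl bromide, CC(C)=CCBr
Why: second directed ortho-metalation/alkylation; the two remaining ring hydrogens are equivalent, so there is no regiochemical issue.

**Step 4**
Reactants: 5, 3,5-dihydroxyacetophenone
Product: 6, 1-[3,5-bis(methoxymethoxy)phenyl]ethan-1-one
Conditions: MOMCl, i-Pr2NEt, CH2Cl2, 0 °C → rt
Reagents that add atoms: chloromethyl methyl ether, COCCl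
Why: standard phenol protection as MOM acetals, stable to base, hydride, organolithium and buffer.

**Step 5**
Reactants: 6
Product: 7, ethyl 3-[3,5-bis(methoxymethoxy)phenyl]-3-oxopropanoate
Conditions: NaH, (EtO)2CO, THF, reflux
Reagents that add atoms: diethyl carbonate, CCOC(=O)OCC
Why: crossed Claisen condensation of the methyl ketone enolate with diethyl carbonate, driven by deprotonation of the β-keto ester product.

**Step 6**
Reactants: 7
Product: 8, ethyl (3R)-3-[3,5-bis(methoxymethoxy)phenyl]-3-hydroxypropanoate
Conditions: ketoreductase (NADPH-dependent, (R)-selective), NADP+ (cat.), i-PrOH (15% v/v), KPi buffer pH 7, 5% DMSO, 30 °C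
Reagents that add atoms: none (two H from i-PrOH via NADPH)
Why: enzymatic asymmetric ketone reduction; the ketoreductase delivers hydride to the si face of the prochiral aryl ketone, giving the (R)-carbinol, the first stereocentre in the route and the future C2.

**Step 7**
Reactants: 8
Product: 9, (3R)-3-[3,5-bis(methoxymethoxy)phenyl]-3-hydroxy-N-methoxy-N-methylpropanamide
Conditions: MeNH(OMe)·HCl, i-PrMgCl, THF, −20 → 0 °C
Reagents that add atoms: N,O-dimethylhydroxylamine hydrochloride, CNOC.Cl
Why: Weinreb amidation of the ester by the magnesium amide; the carbinol is not at an enolisable position and is untouched.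

**Step 8**
Reactants: 9
Product: 10, (3R)-3-[3,5-bis(methoxymethoxy)phenyl]-N-methoxy-N-methyl-3-(triethylsilyloxy)propanamide
Conditions: TESCl, imidazole, DMF, 0 °C → rt
Reagents that add atoms: chlorotriethylsilane, CC[Si](Cl)(CC)CC
Why: O-silylation; TES is chosen because it can later be removed selectively in the presence of a hindered TBS ether.

**Step 9**
Reactants: 4 and 10
Product: 11, (3R)-3-[3,5-bis(methoxymethoxy)phenyl]-1-[2,4,6-tris(methoxymethoxy)-3,5-bis(3-methylbut-2-en-1-yl)phenyl]-3-(triethylsilyloxy)propan-1-one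
Conditions: 4, n-BuLi, THF, 0 °C, 1 h; then 10, −78 → −20 °C; aq. NH4Cl
Reagents that add atoms: none (both partners are numbered reactants)
Why: third directed ortho-metalation at the last ring CH, then Weinreb ketone synthesis; the chelated tetrahedral intermediate prevents over-addition and the carbinol centre is not involved.

**Step 10**
Reactants: 11
Product: 12, (3R)-3-[3,5-bis(methoxymethoxy)phenyl]-1-[2-hydroxy-4,6-bis(methoxymethoxy)-3,5-bis(3-methylbut-2-en-1-yl)phenyl]-3-(triethylsilyloxy)propan-1-one
Conditions: MgBr2·OEt2, Et2O/toluene, 0 °C → rt; aq. NH4Cl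
Reagents that add atoms: none
Why: chelation-controlled acetal cleavage; Mg bridges the ketone and one ortho-OMOM (the two are equivalent), and the resulting H-bonded phenol shuts down cleavage of the second, while non-chelated MOM and TES groups stay.

**Step 11**
Reactants: 12
Product: 13, 2-[(1RS,3R)-3-[3,5-bis(methoxymethoxy)phenyl]-1-hydroxy-3-(triethylsilyloxy)propyl]-3,5-bis(methoxymethoxy)-4,6-bis(3-methylbut-2-en-1-yl)phenol
Conditions: NaBH4, THF/MeOH, 0 °C → rt; basic work-up, used crude
Reagents that add atoms: none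
Why: hydride reduction masks the C4 ketone as an alcohol so the later SN2 at C2 cannot be diverted by β-elimination; the new C4 centre is uncontrolled and is destroyed in step 16.

**Step 12**
Reactants: 13
Product: 14, the bis-TBS ether of 13 (phenol O-TBS and C1-O-TBS; C3-O-TES retained)
Conditions: TBSOTf, 2,6-lutidine, CH2Cl2, −78 → 0 °C
Reagents that add atoms: tert-butyldimethylsilyl triflate, CC(C)(C)[Si](C)(C)OS(=O)(=O)C(F)(F)F
Why: exhaustive silylation with a silyl triflate under non-acidic conditions protects the hindered, ionisation-prone benzylic alcohol; TES, MOM and prenyl groups are inert.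

**Step 13**
Reactants: 14
Product: 15, 2-[(1RS,3R)-1-(tert-butyldimethylsilyloxy)-3-hydroxy-3-[3,5-bis(methoxymethoxy)phenyl]propyl]-3,5-bis(methoxymethoxy)-4,6-bis(3-methylbut-2-en-1-yl)phenol
Conditions: TBAF/AcOH (1:1, 2.2 equiv), THF, 0 °C, monitored
Reagents that add atoms: none
Why: selective fluoride desilylation; the aryl silyl ether and the unhindered secondary TES ether cleave much faster than the secondary TBS ether shielded by the 2,6-disubstituted ring, and buffering avoids both acid and free alkoxide.

**Step 14**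
Reactants: 15
Product: 16, (2S,4RS)-4-(tert-butyldimethylsilyloxy)-5,7-bis(methoxymethoxy)-2-[3,5-bis(methoxymethoxy)phenyl]-6,8-bis(3-methylbut-2-en-1-yl)chromane
Conditions: PPh3, DIAD, THF (0.02 M), 0 °C → rt
Reagents that add atoms: none
Why: intramolecular Mitsunobu etherification; the phenol displaces the activated benzylic alcohol in a 6-exo SN2 with clean inversion, (R) → (2S), and with C4 as a silyl ether there is no acidic α-CH to trigger elimination.

**Step 15**
Reactants: 16
Product: 17, (2S,4RS)-5,7-bis(methoxymethoxy)-2-[3,5-bis(methoxymethoxy)phenyl]-6,8-bis(3-methylbut-2-en-1-yl)chroman-4-ol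
Conditions: TBAF (excess), THF, rt → 40 °C
Reagents that add atoms: none
Why: fluoride desilylation under non-acidic conditions; a flavan has no base-labile stereocentre, so C2 is safe.

**Step 16**
Reactants: 17
Product: 18, (2S)-5,7-bis(methoxymethoxy)-2-[3,5-bis(methoxymethoxy)phenyl]-6,8-bis(3-methylbut-2-en-1-yl)chroman-4-one
Conditions: Dess–Martin periodinane, NaHCO3, CH2Cl2, 0 °C → rt
Reagents that add atoms: none
Why: Dess–Martin oxidation of the benzylic alcohol under neutral buffered conditions; both C4 epimers converge, prenyl alkenes and MOM ethers are inert, and C2 is not enolised.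

**Step 17**
Reactants: 18
Product: 19, (2S)-2-(3,5-dihydroxyphenyl)-5,7-dihydroxy-6,8-bis(3-methylbut-2-en-1-yl)chroman-4-one (target)
Conditions: 3 M aq. HCl/MeOH (1:4), 45 °C, N2, stopped at full conversion
Reagents that add atoms: none
Why: acid-catalysed acetal hydrolysis of the four MOM ethers; flavanones are configurationally stable in acid (racemisation runs through base-mediated ring opening), and mild temperature with short contact limits prenyl/phenol cyclisation to chromans.

## Compound list

1 | phloroglucinol | Oc1cc(O)cc(O)c1 | starting material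
2 | 1,3,5-tris(methoxymethoxy)benzene | COCOc1cc(OCOC)cc(OCOC)c1 | intermediate
3 | 1,3,5-tris(MOMO)-2-prenylbenzene | COCOc1cc(OCOC)c(CC=C(C)C)c(OCOC)c1 | intermediate
4 | 1,3,5-tris(MOMO)-2,4-diprenylbenzene | COCOc1cc(OCOC)c(CC=C(C)C)c(OCOC)c1CC=C(C)C | intermediate
5 | 3,5-dihydroxyacetophenone | CC(=O)c1cc(O)cc(O)c1 | starting material
6 | 3,5-bis(MOMO)acetophenone | CC(=O)c1cc(OCOC)cc(OCOC)c1 | intermediate
7 | ethyl 3-[3,5-bis(MOMO)phenyl]-3-oxopropanoate | CCOC(=O)CC(=O)c1cc(OCOC)cc(OCOC)c1 | intermediate
8 | ethyl (3R)-3-[3,5-bis(MOMO)phenyl]-3-hydroxypropanoate | CCOC(=O)C[C@@H](O)c1cc(OCOC)cc(OCOC)c1 | intermediate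
9 | (3R)-β-hydroxy Weinreb amide | CON(C)C(=O)C[C@@H](O)c1cc(OCOC)cc(OCOC)c1 | intermediate
10 | (3R)-β-(triethylsilyloxy) Weinreb amide | CON(C)C(=O)C[C@@H](O[Si](CC)(CC)CC)c1cc(OCOC)cc(OCOC)c1 | intermediate
11 | (3R)-aryl ketone, A-ring tris-MOM, C3-OTES | O=C(C[C@@H](O[Si](CC)(CC)CC)c1cc(OCOC)cc(OCOC)c1)c1c(OCOC)c(CC=C(C)C)c(OCOC)c(CC=C(C)C)c1OCOC | intermediate
12 | (3R)-2′-hydroxyaryl ketone, C3-OTES | O=C(C[C@@H](O[Si](CC)(CC)CC)c1cc(OCOC)cc(OCOC)c1)c1c(O)c(CC=C(C)C)c(OCOC)c(CC=C(C)C)c1OCOC | intermediate
13 | (1RS,3R)-phenol/benzylic alcohol, C3-OTES | OC(C[C@@H](O[Si](CC)(CC)CC)c1cc(OCOC)cc(OCOC)c1)c1c(O)c(CC=C(C)C)c(OCOC)c(CC=C(C)C)c1OCOC | intermediate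
14 | bis-TBS ether of 13 | CC(C)(C)[Si](C)(C)OC(C[C@@H](O[Si](CC)(CC)CC)c1cc(OCOC)cc(OCOC)c1)c1c(O[Si](C)(C)C(C)(C)C)c(CC=C(C)C)c(OCOC)c(CC=C(C)C)c1OCOC | intermediate
15 | (1RS,3R)-phenol, C3-OH, C1-OTBS | CC(C)(C)[Si](C)(C)OC(C[C@@H](O)c1cc(OCOC)cc(OCOC)c1)c1c(O)c(CC=C(C)C)c(OCOC)c(CC=C(C)C)c1OCOC | intermediate
16 | (2S,4RS)-4-OTBS flavan, tetra-MOM | CC(C)=CCc1c(OCOC)c(CC=C(C)C)c2c(c1OCOC)C(O[Si](C)(C)C(C)(C)C)C[C@@H](c1cc(OCOC)cc(OCOC)c1)O2 | intermediate
17 | (2S,4RS)-flavan-4-ol, tetra-MOM | CC(C)=CCc1c(OCOC)c(CC=C(C)C)c2c(c1OCOC)C(O)C[C@@H](c1cc(OCOC)cc(OCOC)c1)O2 | intermediate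
18 | (2S)-flavanone, tetra-MOM | CC(C)=CCc1c(OCOC)c(CC=C(C)C)c2c(c1OCOC)C(=O)C[C@@H](c1cc(OCOC)cc(OCOC)c1)O2 | intermediate
19 | (2S)-2-(3,5-dihydroxyphenyl)-5,7-dihydroxy-6,8-diprenylchroman-4-one | CC(C)=CCc1c(O)c(CC=C(C)C)c2c(c1O)C(=O)C[C@@H](c1cc(O)cc(O)c1)O2 | target

## Summary

Total steps: 17. Longest linear sequence: 14 (5 → 19, steps 4–17); the A-ring branch (steps 1–3) joins at step 9.

Steps most likely to fail, each with one fallback:

1. **Step 14 (Mitsunobu ring closure).** Risk: elimination or partial ionisation at the benzylic centre, eroding yield or ee. Fallback: abandon SN2 closure and set C2 by C–C bond formation. Build 5,7-bis(MOMO)-6,8-diprenylchromone from 4 (lithiation/acetylation, chelation-controlled ortho-de-MOM, DMF-DMA cyclisation), then run a Rh(I)/chiral-diene asymmetric conjugate addition of 3,5-bis(MOMO)phenylboronic acid.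
2. **Step 13 (selective removal of ArO-TBS and C-O-TES beside the C4 O-TBS).** Risk: loss of the C4 silyl ether or incomplete TES cleavage. Fallback: replace silyl-versus-silyl discrimination with three mechanistically orthogonal groups. Cap the phenol of 12 as an allyl ether (Mitsunobu allylation), reduce, install a single TBS at C4, remove TES with buffered HF·pyridine while the phenol is still capped, then free the phenol with Pd(PPh3)4/morpholine.
3. **Step 17 (global MOM removal with two prenyl groups ortho to emerging phenols).** Risk: acid-induced chroman formation. Fallback: change the protecting-group plan to SEM ethers in place of MOM throughout (same ortho-directing and chelating roles in steps 2, 3, 9 and 10), so the final unmasking uses MgBr2·OEt2 in MeNO2/Et2O or buffered fluoride and no protic acid.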